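**Strategy.** The plan cuts ring A (the methyl ester ring) at C1–C6 and C2–C3. Its C3–C4–C5–C6 segment, with the depside oxygen on C4 and the methyl on C6, maps atom for atom onto triacetic acid lactone. The lactone is therefore O‑acylated with the benzyl‑protected B–C didepside acid, and this pyranyl ester serves as the diene. In one operation a [4+2] addition of methyl 3,3‑dimethoxyacrylate, loss of CO2 and loss of methanol install C1 with its ester and C2 with its oxygen and deliver the whole protected tridepside. Global ether cleavage then gives the target.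

Key step: step 9

Remark: the target has no stereocentre and is achiral, so no enantiocontrol is needed; the sp3 centres formed transiently in step 9 vanish on aromatisation.

**Step 1**
Reactants: 1 orcinaldehyde (2,4-dihydroxy-6-methylbenzaldehyde)
Product: 2 2,4-bis(benzyloxy)-6-methylbenzaldehyde
Conditions: BnBr (2.4 equiv), K2CO3, DMF, 60 °C
Reagents that add atoms: benzyl bromide BrCc1ccccc1
Why: Williamson ether synthesis on both phenoxides, with gentle heating to overcome the hydrogen bond between the 2-OH and the formyl group.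

**Step 2**
Reactants: 2 2,4-bis(benzyloxy)-6-methylbenzaldehyde
Product: 3 2,4-bis(benzyloxy)-6-methylbenzoic acid
Conditions: NaClO2, NaH2PO4, 2-methyl-2-butene, t-BuOH/THF/H2O, 0 °C → rt
Reagents that add atoms: sodium chlorite [Na+].[O-]Cl=O
Why: Pinnick oxidation takes di-ortho-substituted aryl aldehydes to the acids under buffered conditions, and the alkene removes HOCl before it can chlorinate the electron-rich ring.

**Step 3**
Reactants: 3 2,4-bis(benzyloxy)-6-methylbenzoic acid; 1 orcinaldehyde
Product: 5 4-formyl-3-hydroxy-5-methylphenyl 2,4-bis(benzyloxy)-6-methylbenzoate, via ring C acid chloride 4 (not isolated)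
Conditions: (COCl)2, cat. DMF, CH2Cl2, 0 °C → rt; evaporate; then 1 (1.1 equiv), Et3N, cat. DMAP, CH2Cl2, 0 °C → rt
Reagents that add atoms: none
Why: Acid chloride esterification in which only the 4-OH of 1 should react, because it is the more acidic and unhindered phenol while the 2-OH is locked in a hydrogen bond to the formyl oxygen.

**Step 4**
Reactants: 5 4-formyl-3-hydroxy-5-methylphenyl 2,4-bis(benzyloxy)-6-methylbenzoate
Product: 6 3-(benzyloxy)-4-formyl-5-methylphenyl 2,4-bis(benzyloxy)-6-methylbenzoate
Conditions: BnBr (1.3 equiv), K2CO3, DMF, rt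
Reagents that add atoms: benzyl bromide BrCc1ccccc1
Why: Williamson benzylation of the remaining phenol under mild carbonate conditions, which the depside ester should survive because its carbonyl is shielded by two ortho substituents (OBn and Me).

**Step 5**
Reactants: 6 3-(benzyloxy)-4-formyl-5-methylphenyl 2,4-bis(benzyloxy)-6-methylbenzoate
Product: 7 2-(benzyloxy)-4-{[2,4-bis(benzyloxy)-6-methylbenzoyl]oxy}-6-methylbenzoic acid (tribenzyl B–C didepside acid)
Conditions: NaClO2, NaH2PO4, 2-methyl-2-butene, t-BuOH/THF/H2O, 0 °C → rt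
Reagents that add atoms: sodium chlorite [Na+].[O-]Cl=O
Why: Pinnick oxidation in a weakly acidic buffer that leaves the aryl ester and the benzyl ethers untouched.

**Step 6**
Reactants: 7 tribenzyl B–C didepside acid; 8 triacetic acid lactone (4-hydroxy-6-methyl-2H-pyran-2-one)
Product: 10 6-methyl-2-oxo-2H-pyran-4-yl 2-(benzyloxy)-4-{[2,4-bis(benzyloxy)-6-methylbenzoyl]oxy}-6-methylbenzoate, via B–C acid chloride 9 (not isolated)
Conditions: (COCl)2, cat. DMF, CH2Cl2, 0 °C → rt; evaporate; then 8 (1.2 equiv), Et3N, CH2Cl2, −10 → 0 °C (no DMAP)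
Reagents that add atoms: none
Why: O-acylation of the acidic enol (pKa about 5) of the lactone by an aroyl chloride, the analogue of Yamaguchi mixed-anhydride formation with a hindered aroyl chloride; leaving out nucleophilic catalysts avoids the O-to-C3 acyl shift.

**Step 7**
Reactants: 11 methyl cyanoacetate
Product: 13 methyl 3,3,3-trimethoxypropanoate, via Pinner salt 12 (not isolated)
Conditions: HCl (g), MeOH (1.05 equiv), Et2O, 0 °C; then MeOH (excess), rt
Reagents that add atoms: methanol CO
Why: Pinner reaction, in which HCl activates the nitrile for addition of methanol and the imidate hydrochloride is then alcoholysed by excess methanol to the ortho ester as ammonium chloride precipitates.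

**Step 8**
Reactants: 13 methyl 3,3,3-trimethoxypropanoate
Product: 14 methyl 3,3-dimethoxyacrylate
Conditions: neat, cat. TsOH, 150 °C, MeOH distilled off; then vacuum distillation from K2CO3
Reagents that add atoms: none
Why: Acid-catalysed thermal dealcoholation (β-elimination) of an ortho ester to a ketene acetal, favoured by the ester-activated α-hydrogens, the conjugated push–pull product and removal of methanol.

**Step 9**
Reactants: 10 6-methyl-2-oxo-2H-pyran-4-yl ester of the tribenzyl B–C didepside acid; 14 methyl 3,3-dimethoxyacrylate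
Product: 17 methyl 4-{[2-(benzyloxy)-4-{[2,4-bis(benzyloxy)-6-methylbenzoyl]oxy}-6-methylbenzoyl]oxy}-2-methoxy-6-methylbenzoate (tribenzyl tridepside 2-O-methyl ether), via bicyclic lactone adduct 15 (not isolated), via cyclohexadiene 16 (not isolated)
Conditions: 14 (8 equiv), mesitylene, cat. BHT, 165 °C, slow Ar sweep
Reagents that add atoms: none
Why: Proposed new method: the pyranone of 10 reacts as a diene through C3=C4–C5=C6 with the push–pull alkene 14 in a thermal [4+2] cycloaddition that joins pyranone C6 to the ester-bearing CH (ring A C1–C6) and pyranone C3 to the acetal carbon (ring A C2–C3) to give the 2-oxabicyclo[2.2.2]octenone 15; cycloreversion expels the lactone bridge as CO2 to give diene 16, and β-elimination of methanol across C1–C2 aromatises it. The closest known reaction type is the thermal Diels–Alder of 2-pyranones with 1,1-dimethoxyethene or alkynes followed by CO2 loss to give alkoxyarenes and benzoates; the pairing of a 4-acyloxy-6-alkylpyranone with a β,β-dialkoxyacrylate is the unproven part, which is why excess dienophile and a high temperature are specified. Ring A is closed by intermolecular [4+2] annulation, both ring bonds forming in the cycloaddition and the six-membered carbocycle being released by the retro-[4+2]. The sp3 centres of 15 and 16 are transient, so no stereocontrol is required. The selectivity needed is regiochemical (ester next to methyl, methoxy next to H-3) and should follow from matched polarisation, the nucleophilic C3 pairing with the electrophilic acetal carbon and the electrophilic C6 with the nucleophilic α-carbon of 14. Acyl transfer from the vinylogous anhydride is held back by the two ortho substituents that shield the aroyl carbonyl and by sweeping methanol out of the mixture.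

**Step 10**
Reactants: 17 tribenzyl tridepside 2-O-methyl ether
Product: 18 methyl 4-{[4-(2,4-dihydroxy-6-methylbenzoyl)oxy-2-hydroxy-6-methylbenzoyl]oxy}-2-hydroxy-6-methylbenzoate (CNP0212402.0)
Conditions: BCl3 (10 equiv), C6HMe5 (10 equiv), CH2Cl2, −78 → 0 °C; quench CHCl3/MeOH
Reagents that add atoms: none
Why: Lewis acid ether cleavage in which BCl3 chelates between each ortho ether oxygen and its ester carbonyl, chloride removes the methyl group, and pentamethylbenzene traps the benzyl cations by Friedel–Crafts alkylation, while the hindered aryl and methyl esters should persist at low temperature.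

**Compound list**

1 | orcinaldehyde (2,4-dihydroxy-6-methylbenzaldehyde) | Cc1cc(O)cc(O)c1C=O | starting material
2 | 2,4-bis(benzyloxy)-6-methylbenzaldehyde | Cc1cc(OCc2ccccc2)cc(OCc2ccccc2)c1C=O | intermediate
3 | 2,4-bis(benzyloxy)-6-methylbenzoic acid | Cc1cc(OCc2ccccc2)cc(OCc2ccccc2)c1C(=O)O | intermediate
4 | 2,4-bis(benzyloxy)-6-methylbenzoyl chloride (ring C acid chloride, not isolated) | Cc1cc(OCc2ccccc2)cc(OCc2ccccc2)c1C(=O)Cl | intermediate
5 | 4-formyl-3-hydroxy-5-methylphenyl 2,4-bis(benzyloxy)-6-methylbenzoate | Cc1cc(OC(=O)c2c(C)cc(OCc3ccccc3)cc2OCc2ccccc2)cc(O)c1C=O | intermediate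
6 | 3-(benzyloxy)-4-formyl-5-methylphenyl 2,4-bis(benzyloxy)-6-methylbenzoate | Cc1cc(OC(=O)c2c(C)cc(OCc3ccccc3)cc2OCc2ccccc2)cc(OCc2ccccc2)c1C=O | intermediate
7 | 2-(benzyloxy)-4-{[2,4-bis(benzyloxy)-6-methylbenzoyl]oxy}-6-methylbenzoic acid (tribenzyl B–C didepside acid) | Cc1cc(OC(=O)c2c(C)cc(OCc3ccccc3)cc2OCc2ccccc2)cc(OCc2ccccc2)c1C(=O)O | intermediate
8 | triacetic acid lactone (4-hydroxy-6-methyl-2H-pyran-2-one) | Cc1cc(O)cc(=O)o1 | starting material
9 | 2-(benzyloxy)-4-{[2,4-bis(benzyloxy)-6-methylbenzoyl]oxy}-6-methylbenzoyl chloride (B–C acid chloride, not isolated) | Cc1cc(OC(=O)c2c(C)cc(OCc3ccccc3)cc2OCc2ccccc2)cc(OCc2ccccc2)c1C(=O)Cl | intermediate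
10 | 6-methyl-2-oxo-2H-pyran-4-yl 2-(benzyloxy)-4-{[2,4-bis(benzyloxy)-6-methylbenzoyl]oxy}-6-methylbenzoate | Cc1cc(OC(=O)c2c(C)cc(OC(=O)c3c(C)cc(OCc4ccccc4)cc3OCc3ccccc3)cc2OCc2ccccc2)cc(=O)o1 | intermediate
11 | methyl cyanoacetate | COC(=O)CC#N | starting material
12 | methyl 3-imino-3-methoxypropanoate hydrochloride (Pinner salt, not isolated) | COC(=O)CC(=N)OC.Cl | intermediate
13 | methyl 3,3,3-trimethoxypropanoate | COC(=O)CC(OC)(OC)OC | intermediate
14 | methyl 3,3-dimethoxyacrylate | COC(=O)C=C(OC)OC | intermediate
15 | methyl 5-(aroyloxy)-8,8-dimethoxy-1-methyl-3-oxo-2-oxabicyclo[2.2.2]oct-5-ene-7-carboxylate, aroyl = tribenzyl B–C didepside acyl; racemic, endo/exo mixture at C7 expected, all stereocentres transient, so no descriptors are written (not isolated) | CC12C=C(OC(=O)c3c(C)cc(OC(=O)c4c(C)cc(OCc5ccccc5)cc4OCc4ccccc4)cc3OCc3ccccc3)C(C(=O)O1)C(OC)(OC)C2C(=O)OC | intermediate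
16 | methyl 4-(aroyloxy)-6,6-dimethoxy-2-methylcyclohexa-2,4-diene-1-carboxylate, aroyl as in 15; racemic at C1, transient (not isolated) | COC(=O)C1C(C)=CC(OC(=O)c2c(C)cc(OC(=O)c3c(C)cc(OCc4ccccc4)cc3OCc3ccccc3)cc2OCc2ccccc2)=CC1(OC)OC | intermediate
17 | methyl 4-{[2-(benzyloxy)-4-{[2,4-bis(benzyloxy)-6-methylbenzoyl]oxy}-6-methylbenzoyl]oxy}-2-methoxy-6-methylbenzoate | COC(=O)c1c(C)cc(OC(=O)c2c(C)cc(OC(=O)c3c(C)cc(OCc4ccccc4)cc3OCc3ccccc3)cc2OCc2ccccc2)cc1OC | intermediate
18 | methyl 4-{[4-(2,4-dihydroxy-6-methylbenzoyl)oxy-2-hydroxy-6-methylbenzoyl]oxy}-2-hydroxy-6-methylbenzoate (CNP0212402.0, achiral) | COC(=O)c1c(C)cc(OC(=O)c2c(C)cc(OC(=O)c3c(C)cc(O)cc3O)cc2O)cc1O | target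

**Step count.** Total: 10 steps. Longest linear sequence: 8 steps (steps 1–6, 9, 10); the dienophile branch (steps 7–8) joins at step 9.

**Steps most likely to fail**

1. Step 9 (the step carrying the new-method label). The cycloaddition between a weakly polarised diene and a push–pull alkene may be too slow, so that acyl transfer from the vinylogous anhydride to liberated methanol, or thermal oligomerisation of the ketene acetal, outruns ring formation. The fallback uses known depside chemistry and sets out from acid chloride 9, prepared from acid 7 as in step 6. Chloride 9 is used to acylate commercial methyl orsellinate (COC(=O)c1c(C)cc(O)cc1O) at its free 4-OH (Et3N, cat. DMAP, CH2Cl2, 0 °C → rt); the 2-OH is chelated to the ester and should stay unreacted. This should give methyl 4-{[2-(benzyloxy)-4-{[2,4-bis(benzyloxy)-6-methylbenzoyl]oxy}-6-methylbenzoyl]oxy}-2-hydroxy-6-methylbenzoate F1. Hydrogenolysis of the three benzyl ethers (H2, Pd/C, EtOAc/THF, rt) then rejoins the route at target 18.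

2. Step 6. Attack of the pyranone enolate on the di-ortho-substituted acid chloride may be slow, giving time for amine-promoted O-to-C3 acyl migration or for loss of the ortho benzyl group from the acid chloride. The fallback reverses the polarity of the bond formation and sets out from lactone 8 and acid 7. Lactone 8 is converted into 4-bromo-6-methyl-2H-pyran-2-one F2 (Bu4NBr, P2O5, toluene, 100 °C). Acid 7 is converted with Ag2CO3 into silver 2-(benzyloxy)-4-{[2,4-bis(benzyloxy)-6-methylbenzoyl]oxy}-6-methylbenzoate F3. The two are combined in MeCN/toluene at 50 °C in the dark. The carboxylate should add to C4 of this vinylogous acyl bromide and bromide should leave as its silver salt, an extension of the known addition–elimination of O-, N- and S-nucleophiles at C4 of 4-halopyranones. This returns to the route at pyranyl ester 10.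

3. Step 10. Benzyl cations may alkylate the electron-rich resorcinol rings before the scavenger intercepts them. Alternatively, the non-chelated 4-O-benzyl ether of ring C may need Lewis acid exposure long enough to cut a depside ester. The fallback separates the two tasks and sets out from 17. Hydrogenolysis (H2, Pd/C, EtOAc/THF, rt) removes the three benzyl groups without cationic intermediates and should give methyl 4-{[4-(2,4-dihydroxy-6-methylbenzoyl)oxy-2-hydroxy-6-methylbenzoyl]oxy}-2-methoxy-6-methylbenzoate F4. A short chelation-directed demethylation of the single ring A ether ortho to the ester (BCl3, CH2Cl2, −20 → 0 °C) then returns to the route at target 18.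

**Further compounds**

F1 | step 9 | methyl 4-{[2-(benzyloxy)-4-{[2,4-bis(benzyloxy)-6-methylbenzoyl]oxy}-6-methylbenzoyl]oxy}-2-hydroxy-6-methylbenzoate | COC(=O)c1c(C)cc(OC(=O)c2c(C)cc(OC(=O)c3c(C)cc(OCc4ccccc4)cc3OCc3ccccc3)cc2OCc2ccccc2)cc1O
F2 | step 6 | 4-bromo-6-methyl-2H-pyran-2-one | Cc1cc(Br)cc(=O)o1
F3 | step 6 | silver 2-(benzyloxy)-4-{[2,4-bis(benzyloxy)-6-methylbenzoyl]oxy}-6-methylbenzoate | Cc1cc(OC(=O)c2c(C)cc(OCc3ccccc3)cc2OCc2ccccc2)cc(OCc2ccccc2)c1C(=O)[O-].[Ag+]
F4 | step 10 | methyl 4-{[4-(2,4-dihydroxy-6-methylbenzoyl)oxy-2-hydroxy-6-methylbenzoyl]oxy}-2-methoxy-6-methylbenzoate | COC(=O)c1c(C)cc(OC(=O)c2c(C)cc(OC(=O)c3c(C)cc(O)cc3O)cc2O)cc1OC
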